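**Retrosynthetic overview**
1. Hansforester A comes from its hexabenzyl ether by one global hydrogenolysis. No ring is formed in the route: rings A, B and C are all bought as benzene derivatives.
2. Both aryl–C(=O)–O bonds are cut. Each is closed with the same alcohol, the (R)-3-hydroxybutanoate of (R)-1-[3,5-bis(benzyloxy)phenyl]propan-2-ol, which is made once and used twice.
3. The carboxyl group of ring B is added after the first coupling, by formylation and oxidation of the ring that is terminal at that stage. One block therefore serves as both the ring B unit and the ring C unit.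
4. The block comes from its acetoacetate. Ru–BINAP hydrogenation sets the hydroxybutanoate centres, and lipase-selective acetoacetylation sets the arylpropanol centres.
5. The key C–C bond ArCH2–CH(OH)CH3 joins two aldehyde carbons. The hydrazone of 3,5-bis(benzyloxy)benzaldehyde acts as a benzyl-anion equivalent towards acetaldehyde, with loss of N2.

Assumption: the SMILES reads as (R) at all four stereocentres, and the route is built for that isomer.

**Step 1**
Reactants: 1 3,5-bis(benzyloxy)benzaldehyde; 2 hydrazine hydrate; 3 acetaldehyde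
Product: 5 rac-1-[3,5-bis(benzyloxy)phenyl]propan-2-ol, via hydrazone 4 (not isolated)
Conditions: 2 (1.05 equiv per 1), THF, rt, 1 h; then [RuCl2(p-cymene)]2 (1.5 mol%), Me2PCH2CH2PMe2 (3 mol%), K3PO4 (25 mol%), CsF (75 mol%), 3 (0.75 equiv per 1, slow addition in THF), 45 °C, sealed tube, 12 h
Reagents that add atoms: acetaldehyde, CC=O; hydrazine hydrate, NN.O (its nitrogen stays only in 4)
Why: This is a ruthenium-catalysed hydrazone umpolung carbonyl addition (Wolff–Kishner-type), in which the deprotonated, Ru-bound hydrazone delivers its former aldehyde carbon as a benzyl-anion equivalent to the Ru-bound C=O of acetaldehyde through a six-membered transition state and N2 is then lost, so two electrophilic aldehyde carbons are joined and the benzylic carbon arrives already as CH2; benzyl ethers are inert, limiting and slowly added acetaldehyde holds back the mixed azine and aldol side reactions, and the new carbinol centre is racemic here and is set in step 2.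

**Step 2**
Reactants: 5 rac-1-[3,5-bis(benzyloxy)phenyl]propan-2-ol; 6 ethyl acetoacetate
Product: 7 (2R)-1-[3,5-bis(benzyloxy)phenyl]propan-2-yl 3-oxobutanoate
Conditions: Novozym 435 (immobilised Candida antarctica lipase B), 6 (3 equiv), toluene, 4 Å MS, 40 °C, stopped near 50% conversion; chromatography
Reagents that add atoms: ethyl acetoacetate, CCOC(=O)CC(C)=O
Why: This is a lipase-catalysed kinetic resolution by transesterification of a β-keto ester, in which by the Kazlauskas rule CH3 fits the small pocket and CH2Ar the large one, so only the (R)-alcohol is acylated by the acetoacetyl-enzyme, which sets the arylpropanol centre as (R) and installs the C4 acyl unit in the same operation.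

**Step 3**
Reactants: 7 (2R)-1-[3,5-bis(benzyloxy)phenyl]propan-2-yl 3-oxobutanoate
Product: 8 (2R)-1-[3,5-bis(benzyloxy)phenyl]propan-2-yl (3R)-3-hydroxybutanoate
Conditions: RuCl2[(R)-BINAP] (0.5 mol%), H2 (50 bar), EtOH/CH2Cl2, 50 °C
Reagents that add atoms: none
Why: In this Noyori asymmetric hydrogenation of a β-keto ester the chelated keto ester takes hydride on one face from the (R)-BINAP–Ru hydride and gives the (3R)-alcohol under catalyst control (the same sense as methyl acetoacetate to methyl (R)-3-hydroxybutanoate), and the homogeneous catalyst touches neither the benzyl ethers nor the existing centre.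

**Step 4**
Reactants: 9 methyl orsellinate (methyl 2,4-dihydroxy-6-methylbenzoate); 10 benzyl bromide
Product: 12 2,4-bis(benzyloxy)-6-methylbenzoic acid, via methyl ester 11 (not isolated)
Conditions: 10 (2.2 equiv), K2CO3, DMSO, 60 °C; then aq KOH (10 equiv), 100 °C; then aq HCl
Reagents that add atoms: benzyl bromide, BrCc1ccccc1; potassium hydroxide, [K+].[OH-]
Why: A Williamson ether synthesis is followed in the same pot by saponification of the hindered ester with KOH in hot aqueous DMSO, benzyl aryl ethers are stable to base, and no stereocentre is involved.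

**Step 5**
Reactants: 12 2,4-bis(benzyloxy)-6-methylbenzoic acid; 8 (2R)-1-[3,5-bis(benzyloxy)phenyl]propan-2-yl (3R)-3-hydroxybutanoate
Product: 14 (2R)-4-{[(2R)-1-[3,5-bis(benzyloxy)phenyl]propan-2-yl]oxy}-4-oxobutan-2-yl 2,4-bis(benzyloxy)-6-methylbenzoate, via acid chloride 13 (not isolated)
Conditions: (COCl)2, cat. DMF, CH2Cl2, 0 °C to rt, evaporate; then 8, pyridine (3 equiv), DMAP (0.2 equiv), CH2Cl2, 0 °C to rt
Reagents that add atoms: oxalyl chloride, O=C(Cl)C(=O)Cl (chlorine, only in 13)
Why: In this acyl chloride esterification with DMAP acyl transfer the small and very electrophilic acyl chloride overcomes the di-ortho substitution, the carbinol C–O bond is not touched so (3R) is retained, and pyridine at or below rt avoids E1cB loss of the β-aroyloxy group.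

**Step 6**
Reactants: 14 the ring A–hydroxybutanoate–ring C diester from step 5; 15 N,N-dimethylformamide
Product: 17 (2R)-4-{[(2R)-1-[3,5-bis(benzyloxy)-2-formylphenyl]propan-2-yl]oxy}-4-oxobutan-2-yl 2,4-bis(benzyloxy)-6-methylbenzoate, via iminium salt 16 (not isolated)
Conditions: POCl3 (2 equiv), DMF, 0 to 50 °C; then H2O, 0 °C to rt
Reagents that add atoms: N,N-dimethylformamide, CN(C)C=O; water, O
Why: In this Vilsmeier–Haack formylation the weak chloroiminium electrophile attacks only the ring without an acyl substituent, para to one benzyloxy group and ortho to the other, next to the side chain as with 3,5-dialkoxytoluenes and not at the crowded carbon between the two ethers, while the esters and both stereocentres are untouched.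

**Step 7**
Reactants: 17 the aldehyde from step 6
Product: 18 2,4-bis(benzyloxy)-6-[(2R)-2-{[(3R)-3-{[2,4-bis(benzyloxy)-6-methylbenzoyl]oxy}butanoyl]oxy}propyl]benzoic acid
Conditions: NaClO2, NaH2PO4, 2-methylbut-2-ene (20 equiv), t-BuOH/THF/H2O, rt
Reagents that add atoms: sodium chlorite, [Na+].[O-]Cl=O
Why: In this Pinnick oxidation chlorous acid adds to the aldehyde and fragments to the acid at buffered, near-neutral pH that spares esters, benzyl ethers and stereocentres, while the alkene traps HOCl before it can chlorinate the electron-rich rings.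

**Step 8**
Reactants: 18 the ring B acid from step 7; 8 (2R)-1-[3,5-bis(benzyloxy)phenyl]propan-2-yl (3R)-3-hydroxybutanoate
Product: 20 hexa-O-benzyl hansforester A, via acid chloride 19 (not isolated)
Conditions: (COCl)2, cat. DMF, CH2Cl2, 0 °C to rt, evaporate; then 8 (1.1 equiv), pyridine (3 equiv), DMAP (0.2 equiv), CH2Cl2, 0 °C to rt
Reagents that add atoms: oxalyl chloride, O=C(Cl)C(=O)Cl (chlorine, only in 19)
Why: This is the same acyl chloride and DMAP esterification as step 5, in which acylation at oxygen keeps the (3R) centre of 8, the three centres already present are not at reacting atoms, and the mild base protects both β-acyloxy esters from elimination.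

**Step 9**
Reactants: 20 hexa-O-benzyl hansforester A
Product: 21 hansforester A
Conditions: H2 (1 atm), 10% Pd/C, EtOAc/EtOH, rt
Reagents that add atoms: none
Why: Catalytic hydrogenolysis cleaves the six aryl benzyl ethers, and because the four ester C–O bonds are aliphatic or homobenzylic rather than benzylic, they and all four (R) centres survive.

**Compound list**
1 | 3,5-bis(benzyloxy)benzaldehyde | O=Cc1cc(OCc2ccccc2)cc(OCc2ccccc2)c1 | starting material
2 | hydrazine hydrate | NN.O | starting material
3 | acetaldehyde | CC=O | starting material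
4 | (E)-3,5-bis(benzyloxy)benzaldehyde hydrazone | N/N=C/c1cc(OCc2ccccc2)cc(OCc2ccccc2)c1 | intermediate
5 | rac-1-[3,5-bis(benzyloxy)phenyl]propan-2-ol | CC(O)Cc1cc(OCc2ccccc2)cc(OCc2ccccc2)c1 | intermediate
6 | ethyl acetoacetate | CCOC(=O)CC(C)=O | starting material
7 | (2R)-1-[3,5-bis(benzyloxy)phenyl]propan-2-yl 3-oxobutanoate | CC(=O)CC(=O)O[C@H](C)Cc1cc(OCc2ccccc2)cc(OCc2ccccc2)c1 | intermediate
8 | (2R)-1-[3,5-bis(benzyloxy)phenyl]propan-2-yl (3R)-3-hydroxybutanoate | O[C@H](C)CC(=O)O[C@H](C)Cc1cc(OCc2ccccc2)cc(OCc2ccccc2)c1 | intermediate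
9 | methyl orsellinate | COC(=O)c1c(C)cc(O)cc1O | starting material
10 | benzyl bromide | BrCc1ccccc1 | starting material
11 | methyl 2,4-bis(benzyloxy)-6-methylbenzoate | COC(=O)c1c(C)cc(OCc2ccccc2)cc1OCc1ccccc1 | intermediate
12 | 2,4-bis(benzyloxy)-6-methylbenzoic acid | Cc1cc(OCc2ccccc2)cc(OCc2ccccc2)c1C(=O)O | intermediate
13 | 2,4-bis(benzyloxy)-6-methylbenzoyl chloride | Cc1cc(OCc2ccccc2)cc(OCc2ccccc2)c1C(=O)Cl | intermediate
14 | (2R)-4-{[(2R)-1-[3,5-bis(benzyloxy)phenyl]propan-2-yl]oxy}-4-oxobutan-2-yl 2,4-bis(benzyloxy)-6-methylbenzoate | Cc1cc(OCc2ccccc2)cc(OCc2ccccc2)c1C(=O)O[C@H](C)CC(=O)O[C@H](C)Cc1cc(OCc2ccccc2)cc(OCc2ccccc2)c1 | intermediate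
15 | N,N-dimethylformamide | CN(C)C=O | starting material
16 | aryl(dimethyl)iminium dichlorophosphate of 14 (C=NMe2+ at the ring carbon next to the side chain) | Cc1cc(OCc2ccccc2)cc(OCc2ccccc2)c1C(=O)O[C@H](C)CC(=O)O[C@H](C)Cc1cc(OCc2ccccc2)cc(OCc2ccccc2)c1C=[N+](C)C.[O-]P(=O)(Cl)Cl | intermediate
17 | (2R)-4-{[(2R)-1-[3,5-bis(benzyloxy)-2-formylphenyl]propan-2-yl]oxy}-4-oxobutan-2-yl 2,4-bis(benzyloxy)-6-methylbenzoate | Cc1cc(OCc2ccccc2)cc(OCc2ccccc2)c1C(=O)O[C@H](C)CC(=O)O[C@H](C)Cc1cc(OCc2ccccc2)cc(OCc2ccccc2)c1C=O | intermediate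
18 | 2,4-bis(benzyloxy)-6-[(2R)-2-{[(3R)-3-{[2,4-bis(benzyloxy)-6-methylbenzoyl]oxy}butanoyl]oxy}propyl]benzoic acid | Cc1cc(OCc2ccccc2)cc(OCc2ccccc2)c1C(=O)O[C@H](C)CC(=O)O[C@H](C)Cc1cc(OCc2ccccc2)cc(OCc2ccccc2)c1C(=O)O | intermediate
19 | acid chloride of 18 | Cc1cc(OCc2ccccc2)cc(OCc2ccccc2)c1C(=O)O[C@H](C)CC(=O)O[C@H](C)Cc1cc(OCc2ccccc2)cc(OCc2ccccc2)c1C(=O)Cl | intermediate
20 | hexa-O-benzyl hansforester A (all four centres R) | Cc1cc(OCc2ccccc2)cc(OCc2ccccc2)c1C(=O)O[C@H](C)CC(=O)O[C@H](C)Cc1cc(OCc2ccccc2)cc(OCc2ccccc2)c1C(=O)O[C@H](C)CC(=O)O[C@H](C)Cc1cc(OCc2ccccc2)cc(OCc2ccccc2)c1 | intermediate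
21 | hansforester A | Cc1cc(O)cc(O)c1C(=O)O[C@H](C)CC(=O)O[C@H](C)Cc1cc(O)cc(O)c1C(=O)O[C@H](C)CC(=O)O[C@H](C)Cc1cc(O)cc(O)c1 | target

**Step count**
- Total steps: 9.
- Longest linear sequence: 8 (steps 1, 2, 3, 5, 6, 7, 8, 9). Step 4 is the only side branch.
- Alcohol 8 enters twice, in steps 5 and 8.

**Three steps most likely to fail**

Step 1. Formation of the mixed azine, aldol chemistry of acetaldehyde, or plain Wolff–Kishner reduction of 4 may outrun the addition. The fallback sets out from 1 and comes back at 5, and it makes the same bond with a stoichiometric acyl-anion equivalent. Compound 1 with propane-1,3-dithiol and BF3·OEt2 in CH2Cl2 gives 2-[3,5-bis(benzyloxy)phenyl]-1,3-dithiane F1. Deprotonation with n-BuLi in THF at −78 °C and addition to acetaldehyde gives rac-1-{2-[3,5-bis(benzyloxy)phenyl]-1,3-dithian-2-yl}ethan-1-ol F2. Raney Ni, deactivated with acetone so that the benzyl ethers are spared, in EtOH at rt removes the sulfur and gives 5.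

Step 2. The bulky alcohol may be accepted slowly or with a modest selectivity factor, and half of the material is lost in any case. The fallback sets out from 5 and comes back at 7, and it replaces resolution by a redox deracemisation. Dess–Martin periodinane in CH2Cl2 gives 1-[3,5-bis(benzyloxy)phenyl]propan-2-one F3. An anti-Prelog alcohol dehydrogenase (Lactobacillus kefir ADH, NADP+, i-PrOH, buffer/MTBE) reduces it to (2R)-1-[3,5-bis(benzyloxy)phenyl]propan-2-ol F4. Heating F4 with 2,2,6-trimethyl-4H-1,3-dioxin-4-one in toluene at 110 °C gives 7.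

Step 8. The acyl carbon of 19 sits between a benzyloxy group and a branched side chain, so acylation may be slow enough for elimination to the crotonate to compete. The fallback sets out from 7 (together with acid 18) and comes back at 20, and it makes the carboxylate the nucleophile instead of the acyl carbon the electrophile. Hydrogenation of 7 with RuCl2[(S)-BINAP] gives (2R)-1-[3,5-bis(benzyloxy)phenyl]propan-2-yl (3S)-3-hydroxybutanoate F5. A Mitsunobu esterification of F5 with 18 (PPh3, DIAD, toluene, 0 °C) proceeds by SN2 inversion to the (3R)-ester 20.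

**Further compounds**
F1 | step 1 | 2-[3,5-bis(benzyloxy)phenyl]-1,3-dithiane | C1CSC(SC1)c1cc(OCc2ccccc2)cc(OCc2ccccc2)c1
F2 | step 1 | rac-1-{2-[3,5-bis(benzyloxy)phenyl]-1,3-dithian-2-yl}ethan-1-ol | CC(O)C1(SCCCS1)c1cc(OCc2ccccc2)cc(OCc2ccccc2)c1
F3 | step 2 | 1-[3,5-bis(benzyloxy)phenyl]propan-2-one | CC(=O)Cc1cc(OCc2ccccc2)cc(OCc2ccccc2)c1
F4 | step 2 | (2R)-1-[3,5-bis(benzyloxy)phenyl]propan-2-ol | O[C@H](C)Cc1cc(OCc2ccccc2)cc(OCc2ccccc2)c1
F5 | step 8 | (2R)-1-[3,5-bis(benzyloxy)phenyl]propan-2-yl (3S)-3-hydroxybutanoate | O[C@@H](C)CC(=O)O[C@H](C)Cc1cc(OCc2ccccc2)cc(OCc2ccccc2)c1
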